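The oxane ring (O1, C2 = CMe2, C3 = CHBr, C4, C5, C6 = quaternary carbon) is cut at C3. This carbon lies between the oxygen-bearing C2 and C4H2, and it is treated as a one-carbon unit that brings its own bromine. Dibromocarbene adds to the C2=C4 enol-ether bond of a 5-methyl-2,3-dihydrofuran that already carries the tertiary-ether stereocentre C6. C3–C4 and C3–C2 form together, and electrocyclic opening of the cyclopropane breaks the old C2–C4 bond. One operation therefore enlarges the five-membered ring to the oxane and puts bromine on C3. The dihydrofuran comes from an aldol/metathesis-derived cyclohexenyl methyl ketone by chelate-controlled Grignard addition.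

Key step: step 9

Remark on labels: cyclohexane atoms are C1' (on C6), C2' (CHOH), C3', C4' (CMeCl), C5' (CHBr), C6'. "Up" is the face of the cyclohexane that carries C6 and the C2' oxygen. TBS = tert-butyldimethylsilyl.

Remark on the ring halogens: the bulky C1' substituent sits equatorial. Direct Br+/Cl− addition to C4'=C5' should therefore follow trans-diaxial, Markovnikov opening and give the wrong pair of configurations. Steps 11–13 bring bromine to the upper face by way of an epoxide.

Assumption: 17 forms as a mixture of epimers at the ketal carbon C2. This does not matter, because step 10 turns C2 into CMe2.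

Step 1
Reactants: 1 (R)-4-benzyl-1,3-oxazolidin-2-one; 2 pent-4-enoyl chloride
Product: 3 (R)-4-benzyl-3-(pent-4-enoyl)-1,3-oxazolidin-2-one
Conditions: Et3N, DMAP (cat.), CH2Cl2, 0 °C to rt
Reagents that add atoms: none
Why: DMAP-catalysed N-acylation (nucleophilic acyl substitution) of the oxazolidinone, which leaves the auxiliary stereocentre untouched.

Step 2
Reactants: 4 3-methylbut-3-en-1-ol
Product: 5 3-methylbut-3-enal
Conditions: Dess–Martin periodinane, NaHCO3, CH2Cl2, 0 °C; solution used directly
Reagents that add atoms: none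
Why: Buffered Dess–Martin oxidation is neutral and fast, so the β,γ-unsaturated aldehyde should be obtained without moving the double bond into conjugation.

Step 3
Reactants: 3 (R)-4-benzyl-3-(pent-4-enoyl)-1,3-oxazolidin-2-one; 5 3-methylbut-3-enal
Product: 7 (R)-4-benzyl-3-[(2R,3S)-2-allyl-3-hydroxy-5-methylhex-5-enoyl]-1,3-oxazolidin-2-one, via boron enolate 6 (not isolated)
Conditions: Bu2BOTf, Et3N, CH2Cl2, −78 to 0 °C; 5, −78 to 0 °C; then H2O2, MeOH, pH 7 buffer
Reagents that add atoms: none
Why: Evans syn-aldol reaction, in which the (Z)-boron enolate reacts through a Zimmerman–Traxler chair on the face away from the benzyl group and sets C1' (R) and C2' (S) together.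

Step 4
Reactants: 7 syn-aldol imide
Product: 8 (R)-4-benzyl-3-[(1R,6S)-6-hydroxy-4-methylcyclohex-3-ene-1-carbonyl]-1,3-oxazolidin-2-one
Conditions: Grubbs II catalyst (cat.), CH2Cl2, 40 °C
Reagents that add atoms: none
Why: Ring-closing metathesis of the allyl and methallyl arms gives the trisubstituted C4'=C5' cyclohexene, and the syn-aldol relationship becomes the cis C1'/C2' relationship of the ring.

Step 5
Reactants: 8 cyclohexene imide
Product: 9 (1R,6S)-6-hydroxy-N-methoxy-N,4-dimethylcyclohex-3-ene-1-carboxamide
Conditions: MeNH(OMe)·HCl, AlMe3, THF, 0 °C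
Reagents that add atoms: N,O-dimethylhydroxylamine hydrochloride, CNOC.Cl
Why: Aluminium-amide transamidation (Weinreb amide formation) attacks the exocyclic imide carbonyl, assisted by the β-hydroxyl group, and releases the auxiliary without epimerising C1'.

Step 6
Reactants: 9 Weinreb amide
Product: 10 1-[(1R,6S)-6-hydroxy-4-methylcyclohex-3-en-1-yl]ethan-1-one
Conditions: MeMgBr (excess), THF, −78 to 0 °C
Reagents that add atoms: methylmagnesium bromide, C[Mg]Br
Why: Weinreb ketone synthesis, in which the chelated tetrahedral intermediate survives until the quench, so that single addition occurs and C1' keeps its configuration.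

Step 7
Reactants: 10 cis-β-hydroxy methyl ketone; 11 2-(2-bromoethyl)-2-methyl-1,3-dioxolane
Product: 14 tricyclic ketal in which the ketal carbon C2 (bearing CH3 and C4) is bound to O1 on (S)-C6 and to the oxygen on (S)-C2', via Grignard reagent 12 (not isolated), via diol ketal 13 (not isolated)
Conditions: 11, Mg, THF, 25 °C; then 10, CH2Cl2–THF, −78 to −30 °C; then 1 M HCl, THF, rt
Reagents that add atoms: none
Why: Cram-chelate-controlled Grignard addition, in which the magnesium alkoxide of C2'–OH ties up the ketone oxygen and the nucleophile enters on the side of the C1' hydrogen to set C6 (S); acid transketalisation then closes the dioxabicyclo[3.2.1]octane cage, which only this C6 epimer can form with H rather than C3' in the endo position.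

Step 8
Reactants: 14 tricyclic ketal
Product: 15 (S)-2-[(1R,6S)-6-(TBS-oxy)-4-methylcyclohex-3-en-1-yl]-2,5-dimethyl-2,3-dihydrofuran
Conditions: TBSOTf, Et3N, CH2Cl2, 0 °C to rt
Reagents that add atoms: tert-butyldimethylsilyl triflate, CC(C)(C)[Si](C)(C)OS(=O)(=O)C(F)(F)F
Why: Silyl triflate/amine conversion of a ketal into an enol ether, in which the silyl cation takes the less hindered secondary C2' oxygen, the five-membered oxocarbenium ion loses a C4 proton, and the ammonium triflate buffer funnels any exocyclic isomer to the more stable endocyclic enol ether.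

Step 9
Reactants: 15 TBS-protected dihydrofuran
Product: 17 (6S)-3-bromo-2-methoxy-2,6-dimethyl-6-[(1R,6S)-6-(TBS-oxy)-4-methylcyclohex-3-en-1-yl]-5,6-dihydro-2H-pyran, via dibromocyclopropane 16 (not isolated)
Conditions: CHBr3 (1.1 equiv), KOtBu, pentane, −40 to −10 °C; then MeOH, Et3N, rt
Reagents that add atoms: bromoform, BrC(Br)Br; methanol, CO
Why: α-Elimination of HBr from bromoform gives singlet dibromocarbene, which adds in a concerted cheletropic [2+1] step to the electron-rich C2=C4 enol-ether bond of 15, so that C3–C4 and C3–C2 are made together and the three-membered ring of 16 closes cis-fused on the face of the C6 methyl group. The lone pair on O1 then drives a disrotatory 2π-electrocyclic opening (Woodward–Hoffmann–DePuy rule) in which the endo bromide leaves and the old C2–C4 bond breaks, which turns the five-membered ring into the six-membered 2-bromoallyl oxocarbenium ion, and methanol adds at C2. The closest known reaction type is the dihalocarbene one-carbon ring enlargement of 2,3-dihydrofurans, glycals and indenes (Ciamician–Dennstedt type). Ring closures: the cyclopropane closes by suprafacial [2+1] addition and the oxane arises from it by ring enlargement without a further new bond. The stereocentres made at C2 and C4 in 16 are erased again (C4 becomes sp2 and the ketal carbon C2 becomes CMe2 in step 10), C6, C1' and C2' are not touched, and the place of Br on C3 follows from the mechanism. The step needs chemoselectivity for the enol ether over the trisubstituted C4'=C5' alkene, which the oxygen donor secures toward the electrophilic carbene when little excess bromoform is used, as in the selective attack on the enol-ether bond of 1-methoxycyclohexa-1,4-dienes.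

Step 10
Reactants: 17 bromo methyl ketal
Product: 18 (6S)-3-bromo-2,2,6-trimethyl-6-[(1R,6S)-6-(TBS-oxy)-4-methylcyclohex-3-en-1-yl]-5,6-dihydro-2H-pyran
Conditions: AlMe3, CH2Cl2, −78 to 0 °C
Reagents that add atoms: trimethylaluminium, C[Al](C)C
Why: Lewis-acid ionisation of the allylic ketal and methyl transfer from aluminium to the oxygen-bearing terminus of the oxocarbenium ion (Ferrier-type C-alkylation regiochemistry) completes the di-tertiary ether by C–C bond formation and creates no stereocentre.

Step 11
Reactants: 18 cyclic vinyl bromide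
Product: 19 4',5'-epoxide of 18 with the oxygen on the lower face, anti to the axial OTBS group
Conditions: mCPBA, CH2Cl2, 0 °C
Reagents that add atoms: 3-chloroperbenzoic acid, OOC(=O)c1cccc(Cl)c1
Why: Prilezhaev epoxidation picks the electron-rich trisubstituted ring alkene over the electron-poor vinyl bromide and should approach from the face opposite the axial C2' silyl ether.

Step 12
Reactants: 19 epoxide
Product: 20 trans-diaxial bromohydrin with C4'–Br up (tertiary) and C5'–OH down
Conditions: 48% aq. HBr, Et2O, −20 °C
Reagents that add atoms: hydrogen bromide, Br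
Why: Acid-promoted epoxide opening in which the Fürst–Plattner (trans-diaxial) rule and Markovnikov polarisation both direct bromide to the tertiary C4' from the upper face.

Step 13
Reactants: 20 bromohydrin
Product: 22 diequatorial bromochloride with C5'–Br up and C4'–Cl down (4'S,5'S), via diaxial bromochloride 21 (not isolated)
Conditions: SOCl2, pyridine, CH2Cl2, −20 to 0 °C; then MeCN, 75 °C
Reagents that add atoms: thionyl chloride, O=S(Cl)Cl
Why: The axial chlorosulfite at C5' is displaced by the antiperiplanar axial C4' bromine (neighbouring-group participation), chloride opens the upper-face bromonium ion from below to give 21, and heating in a polar solvent brings about the diaxial-to-diequatorial (dyotropic) 1,2-interchange of vicinal halogens, which moves Br to C5' and Cl to C4' on the faces they already occupy.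

Step 14
Reactants: 22 bromochloride vinyl bromide
Product: 23 O-TBS ether of the target
Conditions: Mn(dpm)3 (cat.), PhSiH3, t-BuOOH, i-PrOH, rt
Reagents that add atoms: none
Why: Metal-hydride hydrogen-atom-transfer (Mukaiyama-type) hydrogenation of a haloalkene, in which H• adds to the less hindered C4 and the α-bromo radical at C3 takes the second hydrogen on its open axial face (the other face carries the axial methyl groups on C2 and C6), so that Br ends equatorial and trans to the cyclohexyl group (C3 R) and the alkyl halides are left alone.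

Step 15
Reactants: 23 O-TBS ether of the target
Product: 24 target CNP0323120.1
Conditions: HF·pyridine, THF, 0 °C to rt
Reagents that add atoms: none
Why: Fluoride-mediated silyl ether cleavage under non-basic conditions frees the axial C2' alcohol without E2 loss of the halogens.

Compound list

1 | (R)-4-benzyl-1,3-oxazolidin-2-one | O=C1N[C@H](Cc2ccccc2)CO1 | starting material
2 | pent-4-enoyl chloride | C=CCCC(=O)Cl | starting material
3 | (R)-4-benzyl-3-(pent-4-enoyl)-1,3-oxazolidin-2-one | C=CCCC(=O)N1[C@H](Cc2ccccc2)COC1=O | intermediate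
4 | 3-methylbut-3-en-1-ol | CC(=C)CCO | starting material
5 | 3-methylbut-3-enal | CC(=C)CC=O | intermediate
6 | (Z)-dibutylboron enolate of 3 | C=CC/C=C(\OB(CCCC)CCCC)N1[C@H](Cc2ccccc2)COC1=O | intermediate
7 | syn-aldol imide (2R,3S) | O=C(N1[C@H](Cc2ccccc2)COC1=O)[C@@H]([C@@H](O)CC(C)=C)CC=C | intermediate
8 | cyclohexene imide (1R,6S) | O=C(N1[C@H](Cc2ccccc2)COC1=O)[C@@H]1CC=C(C)C[C@@H]1O | intermediate
9 | Weinreb amide (1R,6S) | CON(C)C(=O)[C@@H]1CC=C(C)C[C@@H]1O | intermediate
10 | cis-β-hydroxy methyl ketone (1R,6S) | CC(=O)[C@@H]1CC=C(C)C[C@@H]1O | intermediate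
11 | 2-(2-bromoethyl)-2-methyl-1,3-dioxolane | CC1(CCBr)OCCO1 | starting material
12 | [2-(2-methyl-1,3-dioxolan-2-yl)ethyl]magnesium bromide | CC1(CC[Mg]Br)OCCO1 | intermediate
13 | diol ketal (C6 S, C1' R, C2' S) | O[C@](C)([C@@H]1CC=C(C)C[C@@H]1O)CCC1(C)OCCO1 | intermediate
14 | tricyclic ketal | C[C@]12CC[C@](C)(O1)[C@@H]1CC=C(C)C[C@@H]1O2 | intermediate
15 | TBS-protected 2,5-dimethyl-2,3-dihydrofuran | CC1=CC[C@](C)(O1)[C@@H]1CC=C(C)C[C@@H]1O[Si](C)(C)C(C)(C)C | intermediate
16 | 6,6-dibromo-2-oxabicyclo[3.1.0]hexane adduct, CBr2 on the face of the C6 methyl group | C[C@]12O[C@](C)([C@@H]3CC=C(C)C[C@@H]3O[Si](C)(C)C(C)(C)C)C[C@H]1C2(Br)Br | intermediate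
17 | 3-bromo-2-methoxy-5,6-dihydro-2H-pyran, epimers at C2 | COC1(C)O[C@](C)([C@@H]2CC=C(C)C[C@@H]2O[Si](C)(C)C(C)(C)C)CC=C1Br | intermediate
18 | 3-bromo-2,2,6-trimethyl-5,6-dihydro-2H-pyran | CC1(C)O[C@](C)([C@@H]2CC=C(C)C[C@@H]2O[Si](C)(C)C(C)(C)C)CC=C1Br | intermediate
19 | lower-face 4',5'-epoxide | CC1(C)O[C@](C)([C@@H]2C[C@H]3O[C@@]3(C)C[C@@H]2O[Si](C)(C)C(C)(C)C)CC=C1Br | intermediate
20 | trans-diaxial bromohydrin | CC1(C)O[C@](C)([C@@H]2C[C@@H](O)[C@](C)(Br)C[C@@H]2O[Si](C)(C)C(C)(C)C)CC=C1Br | intermediate
21 | trans-diaxial 4'-bromo-5'-chloro compound | CC1(C)O[C@](C)([C@@H]2C[C@@H](Cl)[C@](C)(Br)C[C@@H]2O[Si](C)(C)C(C)(C)C)CC=C1Br | intermediate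
22 | trans-diequatorial 5'-bromo-4'-chloro compound | CC1(C)O[C@](C)([C@@H]2C[C@H](Br)[C@@](C)(Cl)C[C@@H]2O[Si](C)(C)C(C)(C)C)CC=C1Br | intermediate
23 | O-TBS ether of the target | CC1(C)O[C@](C)([C@@H]2C[C@H](Br)[C@@](C)(Cl)C[C@@H]2O[Si](C)(C)C(C)(C)C)CC[C@H]1Br | intermediate
24 | CNP0323120.1 | CC1(C)O[C@](C)([C@@H]2C[C@H](Br)[C@@](C)(Cl)C[C@@H]2O)CC[C@H]1Br | target

Total step count: 15. Longest linear sequence: 14 (steps 1 and 3–15; step 2 runs in parallel).

Steps most likely to fail

1. Step 9. The carbene may also attack the ring alkene. The labile adduct may also ionise while tert-butoxide is still present and lose a proton from the C2 methyl group instead of taking up methanol. The fallback sets out from 14 and removes the competing alkene before any carbene is made.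
   - mCPBA should epoxidise 14 on the face away from the ketal cage to give the epoxy ketal F1.
   - HBr should open it trans-diaxially to the bromohydrin ketal F2.
   - SOCl2/pyridine should give the diaxial bromochloride ketal F3, and heating should give the diequatorial bromochloride ketal F4.
   - TBSOTf/Et3N then gives the halogenated dihydrofuran F5, whose only C=C bond is the enol ether.
   - CHBr3/KOtBu gives the halogenated dibromocyclopropane F6, and methanol/Et3N gives the halogenated methyl ketal F7.
   - AlMe3 at −78 °C brings the sequence back to the route at 22.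

2. Step 13. The bromonium ion may return to alkene and BrCl, followed by re-addition on the other face. The tertiary bromide may eliminate, or the halogen interchange may stop short of completion. The fallback sets out from 18 and avoids both the tertiary bromide and the interchange.
   - OsO4/NMO should dihydroxylate the ring alkene from the lower face to give the cis-diol F8.
   - SOCl2/Et3N gives the cyclic sulfite F9, and RuCl3/NaIO4 gives the cyclic sulfate F10.
   - LiBr displaces the axial secondary C5'–O bond with inversion (SN2) to give the bromo sulfate half-ester F11.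
   - Dilute H2SO4 in wet THF gives the trans-diequatorial bromohydrin F12, with C5'–Br up and C4'–OH down.
   - SOCl2 in dioxane without base should replace the tertiary hydroxyl with retention by internal return of the chlorosulfite (SNi), which comes back to the route at 22.

3. Step 14. Hydrogen-atom transfer to the hindered, electron-poor trisubstituted alkene may be slow. Bromine may also be lost by β-scission if hydrogen adds at C3. The fallback sets out from 18 and installs the C3 bromide by substitution before the ring is halogenated.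
   - t-BuLi, then B(OMe)3, gives the alkenylboronate F13, and NaBO3 oxidises it to the oxan-3-one F14.
   - L-Selectride attacks from the equatorial side to give the axial C3 alcohol F15.
   - CBr4/P(n-Oct)3 in toluene (Appel reaction, inversion) gives the equatorial C3 bromide F16.
   - The conditions of steps 11–13 then lead through the saturated epoxide F17, the saturated bromohydrin F18 and the saturated diaxial bromochloride F19.
   - This sequence comes back to the route at 23.

Further compounds

F1 | step 9 | epoxy ketal | C[C@]12CC[C@](C)(O1)[C@@H]1C[C@H]3O[C@@]3(C)C[C@@H]1O2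
F2 | step 9 | bromohydrin ketal | C[C@]12CC[C@](C)(O1)[C@@H]1C[C@@H](O)[C@](C)(Br)C[C@@H]1O2
F3 | step 9 | diaxial bromochloride ketal | C[C@]12CC[C@](C)(O1)[C@@H]1C[C@@H](Cl)[C@](C)(Br)C[C@@H]1O2
F4 | step 9 | diequatorial bromochloride ketal | C[C@]12CC[C@](C)(O1)[C@@H]1C[C@H](Br)[C@@](C)(Cl)C[C@@H]1O2
F5 | step 9 | halogenated dihydrofuran | CC1=CC[C@](C)(O1)[C@@H]1C[C@H](Br)[C@@](C)(Cl)C[C@@H]1O[Si](C)(C)C(C)(C)C
F6 | step 9 | halogenated dibromocyclopropane | C[C@]12O[C@](C)([C@@H]3C[C@H](Br)[C@@](C)(Cl)C[C@@H]3O[Si](C)(C)C(C)(C)C)C[C@H]1C2(Br)Br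
F7 | step 9 | halogenated methyl ketal | COC1(C)O[C@](C)([C@@H]2C[C@H](Br)[C@@](C)(Cl)C[C@@H]2O[Si](C)(C)C(C)(C)C)CC=C1Br
F8 | step 13 | cis-diol | CC1(C)O[C@](C)([C@@H]2C[C@@H](O)[C@@](C)(O)C[C@@H]2O[Si](C)(C)C(C)(C)C)CC=C1Br
F9 | step 13 | cyclic sulfite | CC1(C)O[C@](C)([C@@H]2C[C@H]3OS(=O)O[C@@]3(C)C[C@@H]2O[Si](C)(C)C(C)(C)C)CC=C1Br
F10 | step 13 | cyclic sulfate | CC1(C)O[C@](C)([C@@H]2C[C@H]3OS(=O)(=O)O[C@@]3(C)C[C@@H]2O[Si](C)(C)C(C)(C)C)CC=C1Br
F11 | step 13 | bromo sulfate half-ester | CC1(C)O[C@](C)([C@@H]2C[C@H](Br)[C@@](C)(OS(=O)(=O)O)C[C@@H]2O[Si](C)(C)C(C)(C)C)CC=C1Br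
F12 | step 13 | trans-diequatorial bromohydrin | CC1(C)O[C@](C)([C@@H]2C[C@H](Br)[C@@](C)(O)C[C@@H]2O[Si](C)(C)C(C)(C)C)CC=C1Br
F13 | step 14 | alkenylboronate | CC1(C)O[C@](C)([C@@H]2CC=C(C)C[C@@H]2O[Si](C)(C)C(C)(C)C)CC=C1B(OC)OC
F14 | step 14 | oxan-3-one | CC1(C)O[C@](C)([C@@H]2CC=C(C)C[C@@H]2O[Si](C)(C)C(C)(C)C)CCC1=O
F15 | step 14 | axial C3 alcohol | CC1(C)O[C@](C)([C@@H]2CC=C(C)C[C@@H]2O[Si](C)(C)C(C)(C)C)CC[C@@H]1O
F16 | step 14 | equatorial C3 bromide | CC1(C)O[C@](C)([C@@H]2CC=C(C)C[C@@H]2O[Si](C)(C)C(C)(C)C)CC[C@H]1Br
F17 | step 14 | saturated epoxide | CC1(C)O[C@](C)([C@@H]2C[C@H]3O[C@@]3(C)C[C@@H]2O[Si](C)(C)C(C)(C)C)CC[C@H]1Br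
F18 | step 14 | saturated bromohydrin | CC1(C)O[C@](C)([C@@H]2C[C@@H](O)[C@](C)(Br)C[C@@H]2O[Si](C)(C)C(C)(C)C)CC[C@H]1Br
F19 | step 14 | saturated diaxial bromochloride | CC1(C)O[C@](C)([C@@H]2C[C@@H](Cl)[C@](C)(Br)C[C@@H]2O[Si](C)(C)C(C)(C)C)CC[C@H]1Br
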